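Its constants were drawn at random within sensible limits; the run is a simulation.

Read at 15 min, these flasks show where their intermediate went, to target or to side product, so begin from that fork.

    substrate + catalyst → catalyst + intermediate (k1 = 16000 M⁻¹ s⁻¹, Ea1 = 20.0 kJ mol⁻¹)
    reagent + catalyst + intermediate → catalyst + target (k2 = 74200 M⁻² s⁻¹, Ea2 = 17.0 kJ mol⁻¹)
    intermediate → side product (k3 = 0.0134 s⁻¹, Ea3 = 91.0 kJ mol⁻¹)
    catalyst + added ligand ⇌ idle complex, settled at all times (K4 = 37300 M⁻¹, ΔH4 = −81.0 kJ mol⁻¹)
    2 reagent → self-condensation product (k5 = 0.228 M⁻¹ s⁻¹, Ea5 = 72.0 kJ mol⁻¹)
    (constants at 70 °C)

| setting | Wednesday's | Tuesday's | Sunday's | Monday's |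
|---|---|---|---|---|
| substrate | 20 mM | 20 mM | 20 mM | 20 mM |
| reagent | 22.0 mM | 22.0 mM | 22.0 mM | 22.0 mM |
| catalyst | 11 µM | 11 µM | 11 µM | 11 µM |
| added ligand | 15 µM | 15 µM | 15 µM | 15 µM |
| temperature | 100 °C |  | 85 °C | 70 °C |
| time | 15 min | 15 min | 15 min | 15 min |
| remark |  | at 100 °C until 3.0 min, from then on at 70 °C |  |  |

- a doubled species enters its step squared and goes two at a time
- all constants are for 70 °C and move with temperature by the activation energies and enthalpies

* the flask that comes out highest in amount of target, in percent of the substrate charged, or "all alike" when all lie within 1.5 percentage points (Wednesday's / Tuesday's / Sunday's / Monday's / all alike)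
* target at the end, in percent of the substrate charged, Wednesday's
* target at the end, in percent of the substrate charged, Tuesday's
* target at the end, in percent of the substrate charged, Sunday's
* target at the end, in percent of the substrate charged, Monday's

1. Let r be the branch ratio, a selectivity factor: the rate constant of the target step times free catalyst C times reagent B, over the rate constant of the side step. The share going to target is r/(1+r).

2. You need the constants at 100 °C, and powers of ten make that easy, because the logarithm of each factor grows in proportion to its energy. Self-condensation speeds up 7.6-fold, which is 0.881 powers of ten for 72.0 kJ mol⁻¹. So the side step gains 13.0-fold, the target step 1.61-fold, and the ligand balance constant falls to 3810 M^-1.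

3. Solving that balance with both charges counted, Wednesday's has C = 10.4 µM, and Monday's has 7.66 µM. With B at its charge, r is 0.158 for Wednesday's and 0.934 for Monday's, so the shares are 13.6% and 48.3%.

4. But B does not stay at its charge. In Wednesday's, self-condensation alone gives it a first half-life of 13.1 s, while the intermediate needs a window of 8.37 s, the life of the substrate plus its own. That window is shorter than the half-life by a factor of just 1.57, so the first estimate is too high.

5. Second-order decay divides B by 1.64 at the end of the window. This gives 0.0963, the aged branch ratio: r with B taken at the end of the window. Wednesday's share becomes 8.79%.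

6. Tuesday's should match Wednesday's, because the window is far shorter than the 3.0 min before cooling.

7. Monday's window is 46.7 s, so r ages to 0.636 and the share is 38.9%. The objection is that each target costs one reagent too, and this share of the substrate would cost 7.77 mM out of the 22.0 mM charged. Taking 0.5 of that reagent cost out of the aged B, as a rough mean over the window, lowers the share to 32.0%. I commit to that figure, so Monday's comes out higher than Wednesday's. Sunday's I place between them, without a number.

8. The forecast gives 8.9% for Wednesday's, 8.9% for Tuesday's, 19% for Sunday's and 34% for Monday's, and names Monday's as highest. Its grounds: “Heat therefore hurts.” My Monday's figure lies below its own.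

9. The simulation gives 8.84%, 8.84%, 19.1% and 34.3% in that order, with Monday's highest.

Tuesday's, with its aged ratio 0.0963, reads 8.84% target. A neighbouring flask like Tuesday's is charged with 88 mM of reagent, 4.00 times as much. Its window at 100 °C shortens to 6.93 s, but reagent is divided by 3.12. So the aged ratio is 0.203, just 2.11 times Tuesday's, and the share is 16.9%. That flask ends at 17.8% target and 82.2% side product.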